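**Plan**
Retrosynthesis: the C3 carbinol is traced to a C2-symmetric 3,22-diketone; the C3–O/C22–O bonds and one methyl on each of C2/C23 are cut back to a bis(ε-lactone); O–C7/O–C2 and O–C18/O–C23 are cut by a twofold Baeyer–Villiger retron to a bis(trans-decalone); C12–C13 is cut to two identical allylic bromides.
Enabling feature: each oxepane (O–C2–C3–C4–C5–C6–C7) is the cyclohexanone ring C2–C7 with oxygen inserted between the C2 carbonyl and its more substituted α-carbon, the ring-fusion CH C7, which lies trans to the C6 methyl and next to the cyclohexene ring C6–C11.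
Forward: decalin of each half from (R)-Wieland–Miescher ketone → C12 by carbonylation → C12–C13 by allylic homocoupling → trans ring fusion by hydroboration → both oxepane rings by oxygen insertion → C2/C23 methylation with C3/C22 oxygenation → mono-reduction.
Stereochemistry: C6/C19 come from the Wieland–Miescher ketone; C7/C18 from hydroboration anti to the angular methyl, kept through the migration with retention; C3 from (S)-CBS reduction.

Key step: step 11

Remark: C1–C24 in the discussion follow squalene numbering of the target; compound names use naphthalene or 1-benzoxepine locants; enantiopure (R)-(−)-Wieland–Miescher ketone 1 is taken as purchasable.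

Step 1
Reactants: 1 (R)-(−)-Wieland–Miescher ketone
Product: 2 (8aR)-6,6-(ethane-1,2-diyldisulfanediyl)-8a-methyl-3,4,6,7,8,8a-hexahydronaphthalen-1(2H)-one
Conditions: HSCH2CH2SH, p-TsOH (cat.), AcOH, rt
Reagents that add atoms: ethane-1,2-dithiol, SCCS
Why: Acid-catalysed dithioketalisation should be selective for the conjugated C6 carbonyl because the C1 ketone is neopentyl, and the dithiolane of an enone keeps its alkene at C4a=C5, where the later hydroboration needs it.

Step 2
Reactants: 2 (8aR)-6,6-(ethane-1,2-diyldisulfanediyl)-8a-methyl-3,4,6,7,8,8a-hexahydronaphthalen-1(2H)-one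
Product: 3 (8aR)-8a-methyl-3,4,6,7,8,8a-hexahydronaphthalen-1(2H)-one
Conditions: Raney Ni, EtOH, reflux
Reagents that add atoms: none
Why: Raney-nickel desulfurisation (Mozingo reduction) replaces both C–S bonds by C–H, as in the conversion of steroidal 4-en-3-one dithioketals into 4-enes, and should leave the trisubstituted alkene, the hindered ketone and the quaternary stereocentre in place.

Step 3
Reactants: 3 (8aR)-8a-methyl-3,4,6,7,8,8a-hexahydronaphthalen-1(2H)-one
Product: 5 (8aR)-2,8a-dimethyl-3,4,6,7,8,8a-hexahydronaphthalen-1(2H)-one (C2 epimers), via lithium enolate 4 (not isolated)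
Conditions: LiN(iPr)2, THF, −78 °C; MeI, −78 → 0 °C
Reagents that add atoms: iodomethane, CI; lithium diisopropylamide, CC(C)[N-]C(C)C.[Li+] (lithium of 4 only)
Why: Enolate alkylation: C2 is the only enolisable position because the other α-carbon is quaternary, so the future C10 methyl is introduced there, and its configuration is irrelevant because C2 becomes sp2 in step 4.

Step 4
Reactants: 5 (8aR)-2,8a-dimethyl-3,4,6,7,8,8a-hexahydronaphthalen-1(2H)-one
Product: 7 (8aR)-2,8a-dimethyl-3,4,6,7,8,8a-hexahydronaphthalen-1-yl trifluoromethanesulfonate, via potassium enolate 6 (not isolated)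
Conditions: KN(SiMe3)2, THF, −78 → 0 °C; PhNTf2, −78 °C → rt
Reagents that add atoms: N-phenylbis(trifluoromethanesulfonimide), O=S(=O)(N(c1ccccc1)S(=O)(=O)C(F)(F)F)C(F)(F)F; potassium bis(trimethylsilyl)amide, C[Si](C)(C)[N-][Si](C)(C)C.[K+] (potassium of 6 only)
Why: Enol triflate formation: the enolate can form only toward C2 and so gives the tetrasubstituted C1=C2 alkene (C11=C10 of the target), as is established for 2,2,6-trimethylcyclohexanone.

Step 5
Reactants: 7 (8aR)-2,8a-dimethyl-3,4,6,7,8,8a-hexahydronaphthalen-1-yl trifluoromethanesulfonate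
Product: 8 methyl (8aR)-2,8a-dimethyl-3,4,6,7,8,8a-hexahydronaphthalene-1-carboxylate
Conditions: Pd(OAc)2 (cat.), dppp (cat.), CO (1 atm), MeOH, Et3N, DMF, 70 °C
Reagents that add atoms: carbon monoxide, [C-]#[O+]; methanol, CO
Why: Palladium-catalysed alkoxycarbonylation of an enol triflate (oxidative addition to zerovalent palladium formed in situ, CO insertion, methanolysis of the acyl complex) attaches the carbon that becomes C12 without disturbing the second alkene.

Step 6
Reactants: 8 methyl (8aR)-2,8a-dimethyl-3,4,6,7,8,8a-hexahydronaphthalene-1-carboxylate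
Product: 9 [(8aR)-2,8a-dimethyl-3,4,6,7,8,8a-hexahydronaphthalen-1-yl]methanol
Conditions: iBu2AlH, CH2Cl2, −78 → 0 °C
Reagents that add atoms: none
Why: 1,2-Reduction of the hindered α,β-unsaturated ester by the aluminium hydride should give the primary allylic alcohol, there being no other reducible group.

Step 7
Reactants: 9 [(8aR)-2,8a-dimethyl-3,4,6,7,8,8a-hexahydronaphthalen-1-yl]methanol
Product: 10 (8aR)-1-(bromomethyl)-2,8a-dimethyl-3,4,6,7,8,8a-hexahydronaphthalene
Conditions: CBr4, PPh3, CH2Cl2, 0 °C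
Reagents that add atoms: tetrabromomethane, BrC(Br)(Br)Br
Why: Appel bromination converts the primary allylic alcohol into the bromide under neutral conditions, and an allylic transposition would be harmless because both regioisomers lead to the same allyl intermediate in step 8.

Step 8
Reactants: 10 (8aR)-1-(bromomethyl)-2,8a-dimethyl-3,4,6,7,8,8a-hexahydronaphthalene (two molecules)
Product: 11 1,2-bis[(8aR)-2,8a-dimethyl-3,4,6,7,8,8a-hexahydronaphthalen-1-yl]ethane
Conditions: CoCl(PPh3)3, benzene, rt, Ar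
Reagents that add atoms: none
Why: Reductive (Wurtz-type) homocoupling of allylic halides with the monovalent cobalt complex is known to join allyl units head to head and should form C12–C13, because the other allyl terminus (C10) is fully substituted, while two identical enantiomers can give only the C2-symmetric product.

Step 9
Reactants: 11 1,2-bis[(8aR)-2,8a-dimethyl-3,4,6,7,8,8a-hexahydronaphthalen-1-yl]ethane
Product: 13 5,5'-(ethane-1,2-diyl)bis[(1S,4aR,8aS)-4a,6-dimethyl-1,2,3,4,4a,7,8,8a-octahydronaphthalen-1-ol], via bis(alkylborane) 12 (not isolated)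
Conditions: BH3·THF, THF, 0 °C → rt; NaOH, H2O2, 0 °C → rt
Reagents that add atoms: hydrogen peroxide, OO; borane–tetrahydrofuran, B.C1CCOC1 (boron of 12 only)
Why: Hydroboration–oxidation: borane should add syn to each trisubstituted ring-fusion alkene from the face opposite the angular methyl, as with steroidal 4-enes and 5-enes, so the new ring-fusion hydrogen (C7, C18) is trans to the methyl and the carbinol carbon is set on the face of that hydrogen, while the far more hindered tetrasubstituted alkenes should remain.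

Step 10
Reactants: 13 5,5'-(ethane-1,2-diyl)bis[(1S,4aR,8aS)-4a,6-dimethyl-1,2,3,4,4a,7,8,8a-octahydronaphthalen-1-ol]
Product: 14 5,5'-(ethane-1,2-diyl)bis[(4aR,8aS)-4a,6-dimethyl-3,4,4a,7,8,8a-hexahydronaphthalen-1(2H)-one]
Conditions: Dess–Martin periodinane, pyridine, CH2Cl2, 0 °C → rt
Reagents that add atoms: none
Why: Dess–Martin oxidation under buffered, non-enolising conditions should give both ketones without epimerising the adjacent ring-fusion CH and without touching the alkenes.

Step 11
Reactants: 14 5,5'-(ethane-1,2-diyl)bis[(4aR,8aS)-4a,6-dimethyl-3,4,4a,7,8,8a-hexahydronaphthalen-1(2H)-one]; 15 bis(trimethylsilyl) peroxide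
Product: 17 6,6'-(ethane-1,2-diyl)bis[(5aS,9aS)-5a,7-dimethyl-4,5,5a,8,9,9a-hexahydro-1-benzoxepin-2(3H)-one], via bis(Criegee adduct) 16 (not isolated)
Conditions: (Me3SiO)2, SnCl4 (cat.), trans-cyclohexane-1,2-diamine (cat.), 4 Å MS, CH2Cl2, 0 °C → rt
Reagents that add atoms: bis(trimethylsilyl) peroxide (15), C[Si](C)(C)OO[Si](C)(C)C
Why: The SnCl4–diamine complex activates each ketone for addition of the silyl peroxide to give the silylated Criegee adduct 16, in which the ring-fusion carbon (C7, C18), antiperiplanar to the O–O bond, shifts from carbon to oxygen with loss of Me3SiO−, so that O–C7/O–C2 and O–C18/O–C23 are formed. The closest known reaction type is the Baeyer–Villiger oxidation of 2-alkylcyclohexanones such as trans-1-decalones with bis(trimethylsilyl) peroxide and a Lewis acid. Each seven-membered lactone arises by ring expansion of a cyclohexanone through this 1,2-shift, not by an end-to-end cyclisation. No stereocentre is created: the migrating carbon keeps its configuration, so the trans relation between H at C7 and the C6 methyl set in step 9 is carried into the ring. The step needs migration of the secondary ring-fusion carbon in preference to the C3 methylene (migratory aptitude), no enolisation toward C7 before migration (aprotic, weakly acidic medium at low temperature) and oxidation of C=O beside two tetrasubstituted alkenes (a peroxide that becomes an oxidant only after carbonyl addition and is no epoxidising agent).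

Step 12
Reactants: 17 6,6'-(ethane-1,2-diyl)bis[(5aS,9aS)-5a,7-dimethyl-4,5,5a,8,9,9a-hexahydro-1-benzoxepin-2(3H)-one]
Product: 19 bis(ketene acetal diphenyl phosphate) of 17, via bis(potassium enolate) 18 (not isolated)
Conditions: KN(SiMe3)2, THF–HMPA, −78 °C; (PhO)2P(O)Cl
Reagents that add atoms: diphenyl phosphorochloridate, O=P(Cl)(Oc1ccccc1)Oc1ccccc1; potassium bis(trimethylsilyl)amide, C[Si](C)(C)[N-][Si](C)(C)C.[K+] (potassium of 18 only)
Why: O-Phosphorylation of lactone enolates to cyclic ketene acetal phosphates is a standard activation of medium-ring lactones, and C3/C22 carry the only acidic hydrogens.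

Step 13
Reactants: 19 bis(ketene acetal diphenyl phosphate) of 17
Product: 20 1,2-bis[(5aS,9aS)-2,5a,7-trimethyl-4,5,5a,8,9,9a-hexahydro-1-benzoxepin-6-yl]ethane
Conditions: MeZnCl, Pd(PPh3)4 (cat.), THF, rt → 50 °C
Reagents that add atoms: methylzinc chloride, C[Zn]Cl
Why: Negishi coupling of a ketene acetal phosphate (oxidative addition of the C–O bond to zerovalent palladium, transmetalation from zinc, reductive elimination) puts the first methyl on C2 and C23 while the ring C–O bonds made in step 11 stay intact.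

Step 14
Reactants: 20 1,2-bis[(5aS,9aS)-2,5a,7-trimethyl-4,5,5a,8,9,9a-hexahydro-1-benzoxepin-6-yl]ethane
Product: 22 6,6'-(ethane-1,2-diyl)bis[(5aS,9aS)-2,2,5a,7-tetramethyl-2,3,4,5,5a,8,9,9a-octahydro-1-benzoxepin-3-ol] (C3 epimers), via bis(epoxide) 21 (not isolated)
Conditions: DMDO, CH2Cl2, −78 °C; then AlMe3, −78 → 0 °C
Reagents that add atoms: dimethyldioxirane, CC1(C)OO1; trimethylaluminium, C[Al](C)C
Why: Enol ether epoxidation followed by AlMe3 opening of the epoxy acetal is a known way to a tertiary ether carbon with a neighbouring hydroxyl: the electron-rich enol ethers should react with the neutral dioxirane before the hindered tetrasubstituted alkenes, AlMe3 then opens the epoxide to the tertiary oxocarbenium ion and transfers methyl to C2/C23, which become non-stereogenic, and the C3/C22 configuration set by the face of epoxidation need not be controlled because step 15 removes it.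

Step 15
Reactants: 22 6,6'-(ethane-1,2-diyl)bis[(5aS,9aS)-2,2,5a,7-tetramethyl-2,3,4,5,5a,8,9,9a-octahydro-1-benzoxepin-3-ol]
Product: 23 6,6'-(ethane-1,2-diyl)bis[(5aS,9aS)-2,2,5a,7-tetramethyl-4,5,5a,8,9,9a-hexahydro-1-benzoxepin-3(2H)-one]
Conditions: Dess–Martin periodinane, pyridine, CH2Cl2, rt
Reagents that add atoms: none
Why: Dess–Martin oxidation of the hindered secondary alcohols should converge all C3/C22 epimers on one C2-symmetric diketone, and neither α-position of the new ketones carries a stereocentre that could epimerise.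

Step 16
Reactants: 23 6,6'-(ethane-1,2-diyl)bis[(5aS,9aS)-2,2,5a,7-tetramethyl-4,5,5a,8,9,9a-hexahydro-1-benzoxepin-3(2H)-one]
Product: 24 target
Conditions: (S)-2-methyl-CBS-oxazaborolidine (cat.), BH3·SMe2 (0.6 equiv), THF, −20 °C
Reagents that add atoms: none
Why: Corey–Bakshi–Shibata reduction with a deficit of hydride should reduce one of the two equivalent, remote ketones, the (S)-catalyst distinguishing the quaternary C2 from the C4 methylene to give the (3R)-carbinol under catalyst control, with recovered 23 and over-reduced diol (through step 15) returned to the sequence.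

**Compound list**
1 | (R)-(−)-Wieland–Miescher ketone, (8aR)-8a-methyl-3,4,8,8a-tetrahydronaphthalene-1,6(2H,7H)-dione | C[C@@]12CCC(=O)C=C1CCCC2=O | starting material
2 | (8aR)-6,6-(ethane-1,2-diyldisulfanediyl)-8a-methyl-3,4,6,7,8,8a-hexahydronaphthalen-1(2H)-one (C6 dithiolane of 1) | C[C@@]12CCC3(SCCS3)C=C1CCCC2=O | intermediate
3 | (8aR)-8a-methyl-3,4,6,7,8,8a-hexahydronaphthalen-1(2H)-one | C[C@@]12CCCC=C1CCCC2=O | intermediate
4 | lithium enolate of 3 (C1–O−, C1=C2) | C[C@@]12CCCC=C1CCC=C2[O-].[Li+] | intermediate (not isolated)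
5 | (8aR)-2,8a-dimethyl-3,4,6,7,8,8a-hexahydronaphthalen-1(2H)-one, mixture of C2 epimers | C[C@@]12CCCC=C1CCC(C)C2=O | intermediate
6 | potassium enolate of 5 (C1–O−, C1=C2) | C[C@@]12CCCC=C1CCC(C)=C2[O-].[K+] | intermediate (not isolated)
7 | (8aR)-2,8a-dimethyl-3,4,6,7,8,8a-hexahydronaphthalen-1-yl trifluoromethanesulfonate | C[C@@]12CCCC=C1CCC(C)=C2OS(=O)(=O)C(F)(F)F | intermediate
8 | methyl (8aR)-2,8a-dimethyl-3,4,6,7,8,8a-hexahydronaphthalene-1-carboxylate | C[C@@]12CCCC=C1CCC(C)=C2C(=O)OC | intermediate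
9 | [(8aR)-2,8a-dimethyl-3,4,6,7,8,8a-hexahydronaphthalen-1-yl]methanol | C[C@@]12CCCC=C1CCC(C)=C2CO | intermediate
10 | (8aR)-1-(bromomethyl)-2,8a-dimethyl-3,4,6,7,8,8a-hexahydronaphthalene | C[C@@]12CCCC=C1CCC(C)=C2CBr | intermediate
11 | 1,2-bis[(8aR)-2,8a-dimethyl-3,4,6,7,8,8a-hexahydronaphthalen-1-yl]ethane (C2-symmetric tetraene) | C(CC1=C(C)CCC2=CCCC[C@@]12C)C1=C(C)CCC2=CCCC[C@@]12C | intermediate
12 | bis(alkylborane): 13 with BH2 in place of each OH, boron on the face of the ring-fusion hydrogen | C(CC1=C(C)CC[C@@H]2[C@@H](B)CCC[C@@]12C)C1=C(C)CC[C@@H]2[C@@H](B)CCC[C@@]12C | intermediate (not isolated)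
13 | 5,5'-(ethane-1,2-diyl)bis[(1S,4aR,8aS)-4a,6-dimethyl-1,2,3,4,4a,7,8,8a-octahydronaphthalen-1-ol] (bis(trans-decalol)) | C(CC1=C(C)CC[C@@H]2[C@@H](O)CCC[C@@]12C)C1=C(C)CC[C@@H]2[C@@H](O)CCC[C@@]12C | intermediate
14 | 5,5'-(ethane-1,2-diyl)bis[(4aR,8aS)-4a,6-dimethyl-3,4,4a,7,8,8a-hexahydronaphthalen-1(2H)-one] (bis(trans-decalone)) | C(CC1=C(C)CC[C@@H]2C(=O)CCC[C@@]12C)C1=C(C)CC[C@@H]2C(=O)CCC[C@@]12C | intermediate
15 | bis(trimethylsilyl) peroxide | C[Si](C)(C)OO[Si](C)(C)C | starting material
16 | bis(Criegee adduct): each C=O of 14 as C(OSiMe3)(OOSiMe3) | C(CC1=C(C)CC[C@@H]2C(O[Si](C)(C)C)(OO[Si](C)(C)C)CCC[C@@]12C)C1=C(C)CC[C@@H]2C(O[Si](C)(C)C)(OO[Si](C)(C)C)CCC[C@@]12C | intermediate (not isolated)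
17 | 6,6'-(ethane-1,2-diyl)bis[(5aS,9aS)-5a,7-dimethyl-4,5,5a,8,9,9a-hexahydro-1-benzoxepin-2(3H)-one] (bis(ε-lactone)) | C(CC1=C(C)CC[C@@H]2OC(=O)CCC[C@@]12C)C1=C(C)CC[C@@H]2OC(=O)CCC[C@@]12C | intermediate
18 | bis(potassium enolate) of 17 | [K+].[K+].C(CC1=C(C)CC[C@@H]2OC([O-])=CCC[C@@]12C)C1=C(C)CC[C@@H]2OC([O-])=CCC[C@@]12C | intermediate (not isolated)
19 | bis(ketene acetal diphenyl phosphate) of 17: each lactone as the 2-[(diphenoxyphosphoryl)oxy]-4,5,5a,8,9,9a-hexahydro-1-benzoxepine, (5aS,9aS) | C(CC1=C(C)CC[C@@H]2OC(OP(=O)(Oc3ccccc3)Oc3ccccc3)=CCC[C@@]12C)C1=C(C)CC[C@@H]2OC(OP(=O)(Oc3ccccc3)Oc3ccccc3)=CCC[C@@]12C | intermediate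
20 | 1,2-bis[(5aS,9aS)-2,5a,7-trimethyl-4,5,5a,8,9,9a-hexahydro-1-benzoxepin-6-yl]ethane (bis(cyclic enol ether)) | C(CC1=C(C)CC[C@@H]2OC(C)=CCC[C@@]12C)C1=C(C)CC[C@@H]2OC(C)=CCC[C@@]12C | intermediate
21 | bis(2,3-epoxide) of 20 (epoxide configuration not controlled) | C(CC1=C(C)CC[C@@H]2OC3(C)OC3CC[C@@]12C)C1=C(C)CC[C@@H]2OC3(C)OC3CC[C@@]12C | intermediate (not isolated)
22 | 6,6'-(ethane-1,2-diyl)bis[(5aS,9aS)-2,2,5a,7-tetramethyl-2,3,4,5,5a,8,9,9a-octahydro-1-benzoxepin-3-ol], mixture of C3 epimers | C(CC1=C(C)CC[C@@H]2OC(C)(C)C(O)CC[C@@]12C)C1=C(C)CC[C@@H]2OC(C)(C)C(O)CC[C@@]12C | intermediate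
23 | 6,6'-(ethane-1,2-diyl)bis[(5aS,9aS)-2,2,5a,7-tetramethyl-4,5,5a,8,9,9a-hexahydro-1-benzoxepin-3(2H)-one] (C2-symmetric diketone) | C(CC1=C(C)CC[C@@H]2OC(C)(C)C(=O)CC[C@@]12C)C1=C(C)CC[C@@H]2OC(C)(C)C(=O)CC[C@@]12C | intermediate
24 | (5aS,9aS)-6-{2-[(3R,5aS,9aS)-3-hydroxy-2,2,5a,7-tetramethyl-2,3,4,5,5a,8,9,9a-octahydro-1-benzoxepin-6-yl]ethyl}-2,2,5a,7-tetramethyl-4,5,5a,8,9,9a-hexahydro-1-benzoxepin-3(2H)-one | CC1=C(CCC2=C(C)CC[C@@H]3OC(C)(C)[C@H](O)CC[C@@]23C)[C@]2(C)CCC(=O)C(C)(C)O[C@H]2CC1 | target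

**Step count and risks**
Total step count: 16. Longest linear sequence: 16 steps from 1; the route is linear, and step 8 joins two molecules of 10.

Step 14 (epoxidation and methylation). The dioxirane may also epoxidise the tetrasubstituted ring alkenes, or the epoxy acetal may suffer a hydride shift before methyl transfer. The fallback sets out from 17, bypasses steps 12–14 and returns at 22. It introduces the C3/C22 oxygen by enolate hydroxylation, which leaves alkenes alone, and the second methyl by ionic substitution. The lactone potassium enolates (KN(SiMe3)2, THF, −78 °C) would be hydroxylated with 2-(phenylsulfonyl)-3-phenyloxaziridine to the bis(3-hydroxy lactone) F1. Silylation (tBuMe2SiOTf, 2,6-lutidine) would give the bis(silyl ether) F2. MeLi at −78 °C would add once to each lactone to give the bis(methyl lactol) F3. Me3SiOTf would ionise F3 to the cyclic oxocarbenium ion, which AlMe3 methylates to the bis(3-silyloxy-2,2-dimethyloxepane) F4. Bu4NF would then release 22.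

Step 8 (allylic homocoupling). Coupling may occur through the fully substituted allyl terminus, or the allyl intermediate may be reduced or disproportionate instead of dimerising. The fallback sets out from 10 and returns at 11, forming C12–C13 by a Biellmann-type sulfone alkylation. Half of 10 with PhSO2Na in DMF would give the allylic sulfone F5. Its lithio derivative (n-BuLi, THF, −78 °C) would be alkylated with the other half of 10 to the coupled sulfone F6. Palladium-catalysed desulfonylation (LiBHEt3, PdCl2(dppp), THF, 0 °C), with hydride delivered to the less hindered allyl terminus, would give 11.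

Step 9 (twofold hydroboration). Facial selectivity may be insufficient once multiplied over two sites, and the tetrasubstituted alkenes may be partly hydroborated. The fallback sets out from 8 and returns at 13. It moves the hydroboration to the monomer, where the tetrasubstituted alkene is deactivated by the ester and the ring-fusion isomers can be separated. BH3·SMe2 then NaBO3 on 8 would give the trans-fused hydroxy ester F7. tBuMe2SiCl and imidazole would give the silyl ether ester F8. iBu2AlH would give the allylic alcohol F9, and CBr4/PPh3 the allylic bromide F10. CoCl(PPh3)3 would couple F10 to the dimeric bis(silyl ether) F11, and Bu4NF would release 13.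

**Further compounds**
F1 | step 14 | bis(3-hydroxy lactone): 17 with OH at C3 of each lactone (C3 epimers) | C(CC1=C(C)CC[C@@H]2OC(=O)C(O)CC[C@@]12C)C1=C(C)CC[C@@H]2OC(=O)C(O)CC[C@@]12C
F2 | step 14 | bis(silyl ether): F1 as its bis(tert-butyldimethylsilyl) ether | C(CC1=C(C)CC[C@@H]2OC(=O)C(O[Si](C)(C)C(C)(C)C)CC[C@@]12C)C1=C(C)CC[C@@H]2OC(=O)C(O[Si](C)(C)C(C)(C)C)CC[C@@]12C
F3 | step 14 | bis(methyl lactol): each lactone C=O of F2 as C(CH3)(OH) | C(CC1=C(C)CC[C@@H]2OC(C)(O)C(O[Si](C)(C)C(C)(C)C)CC[C@@]12C)C1=C(C)CC[C@@H]2OC(C)(O)C(O[Si](C)(C)C(C)(C)C)CC[C@@]12C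
F4 | step 14 | bis(3-silyloxy-2,2-dimethyloxepane): 22 as its bis(tert-butyldimethylsilyl) ether | C(CC1=C(C)CC[C@@H]2OC(C)(C)C(O[Si](C)(C)C(C)(C)C)CC[C@@]12C)C1=C(C)CC[C@@H]2OC(C)(C)C(O[Si](C)(C)C(C)(C)C)CC[C@@]12C
F5 | step 8 | allylic sulfone: (8aR)-2,8a-dimethyl-1-[(phenylsulfonyl)methyl]-3,4,6,7,8,8a-hexahydronaphthalene | C[C@@]12CCCC=C1CCC(C)=C2CS(=O)(=O)c1ccccc1
F6 | step 8 | coupled sulfone: 11 with a phenylsulfonyl group on one carbon of the ethane bridge | O=S(=O)(c1ccccc1)C(CC1=C(C)CCC2=CCCC[C@@]12C)C1=C(C)CCC2=CCCC[C@@]12C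
F7 | step 9 | hydroxy ester: methyl (4aS,5S,8aR)-5-hydroxy-2,8a-dimethyl-3,4,4a,5,6,7,8,8a-octahydronaphthalene-1-carboxylate | COC(=O)C1=C(C)CC[C@@H]2[C@@H](O)CCC[C@@]12C
F8 | step 9 | silyl ether ester: F7 as its tert-butyldimethylsilyl ether | COC(=O)C1=C(C)CC[C@@H]2[C@@H](O[Si](C)(C)C(C)(C)C)CCC[C@@]12C
F9 | step 9 | allylic alcohol: F8 with CH2OH in place of CO2Me | OCC1=C(C)CC[C@@H]2[C@@H](O[Si](C)(C)C(C)(C)C)CCC[C@@]12C
F10 | step 9 | allylic bromide: F9 with CH2Br in place of CH2OH | BrCC1=C(C)CC[C@@H]2[C@@H](O[Si](C)(C)C(C)(C)C)CCC[C@@]12C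
F11 | step 9 | dimeric bis(silyl ether): 13 as its bis(tert-butyldimethylsilyl) ether | C(CC1=C(C)CC[C@@H]2[C@@H](O[Si](C)(C)C(C)(C)C)CCC[C@@]12C)C1=C(C)CC[C@@H]2[C@@H](O[Si](C)(C)C(C)(C)C)CCC[C@@]12C
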